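## Plan

- **Retrosynthesis:** The phenol is unmasked last. Both CH2OH groups trace back to ethyl esters (one reduction), and the trans ring to the cis ring (epimerisation at C3). The C2–C3 bond of the dihydrofuran ring (ring C) is then cut, leaving an achiral aryl benzyl ether with a diazoacetate at the future C3. Cutting C3–C3a, the alkene and O1–CH2 leads to 5-iodovanillin, syringaldehyde, ethyl diazoacetate and a stabilised ylide.
- **Enabling feature:** C2–H is both benzylic to the syringyl ring (ring B) and α to O1, and it lies 1,5 to C3. C3 carries ring A as a donor and a carbon that can stand at the ester level as an acceptor. C3 can therefore be a donor/acceptor rhodium carbene, with C2–H as its hydridic partner.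
- **Forward:** Rings A and B are bought and joined through O1 (Mitsunobu). The side chain is set (Wittig) and the diazoacetate is installed (palladium coupling). Ring C, the only ring made, closes by enantioselective 1,5 C–H insertion.
- **Stereochemistry:** C2 (S) comes from the chiral dirhodium catalyst, C3 from thermodynamic equilibration against C2 (cis to trans), and the E alkene from the stabilised ylide.

Key step: step 6

Assumption: the sense of induction of dirhodium tetrakis(N-phthaloyl-tert-leucinate) in this insertion is taken to be S ligand to 2R and R ligand to 2S, as for simpler 2-(benzyloxy)aryl diazoacetates. If the substrate responds in the opposite sense, the S catalyst replaces the R catalyst and nothing else changes.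

Abbreviations: TIPS = triisopropylsilyl; Rh2(R-PTTL)4 = dirhodium tetrakis[N-phthaloyl-(R)-tert-leucinate]; DIAD = diisopropyl azodicarboxylate.

## Route

Step 1
Reactants: 1 syringaldehyde (4-hydroxy-3,5-dimethoxybenzaldehyde)
Product: 2 3,5-dimethoxy-4-(triisopropylsilyloxy)benzaldehyde
Conditions: TIPSCl, imidazole, DMF, rt
Reagents that add atoms: triisopropylsilyl chloride, CC(C)[Si](Cl)(C(C)C)C(C)C
Why: Imidazole-promoted silyl ether formation at the phenol; the bulky TIPS group between two ortho methoxy groups should withstand ethoxide, i-Bu2AlH and the palladium and rhodium steps, yet leave with fluoride at the end without touching the cinnamyl alcohol.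

Step 2
Reactants: 2 3,5-dimethoxy-4-(triisopropylsilyloxy)benzaldehyde
Product: 3 [3,5-dimethoxy-4-(triisopropylsilyloxy)phenyl]methanol
Conditions: NaBH4, MeOH–THF, 0 °C
Reagents that add atoms: none
Why: Borohydride reduction of an aromatic aldehyde to the benzylic alcohol, to which the aryl silyl ether is inert.

Step 3
Reactants: 3 [3,5-dimethoxy-4-(triisopropylsilyloxy)phenyl]methanol; 4 5-iodovanillin (4-hydroxy-3-iodo-5-methoxybenzaldehyde)
Product: 5 4-{[3,5-dimethoxy-4-(triisopropylsilyloxy)phenyl]methoxy}-3-iodo-5-methoxybenzaldehyde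
Conditions: PPh3, DIAD, THF, 0 °C to rt
Reagents that add atoms: none
Why: Mitsunobu etherification, in which the acidic ortho-iodinated phenol 4 is a good pronucleophile and the primary benzylic alcohol is activated in the flask, so no labile electron-rich benzylic halide must be isolated; this forms the O1–CH2 bond whose CH2 becomes C2.

Step 4
Reactants: 5 4-{[3,5-dimethoxy-4-(triisopropylsilyloxy)phenyl]methoxy}-3-iodo-5-methoxybenzaldehyde; 6 ethyl (triphenylphosphoranylidene)acetate
Product: 7 ethyl (E)-3-(4-{[3,5-dimethoxy-4-(triisopropylsilyloxy)phenyl]methoxy}-3-iodo-5-methoxyphenyl)prop-2-enoate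
Conditions: toluene, 80 °C
Reagents that add atoms: none
Why: Wittig olefination with a stabilised ylide gives the E enoate under neutral conditions and converts the aldehyde, which could trap a rhodium carbene as a carbonyl ylide, into an electron-poor alkene that a donor/acceptor carbene ignores.

Step 5
Reactants: 7 ethyl (E)-3-(4-{[3,5-dimethoxy-4-(triisopropylsilyloxy)phenyl]methoxy}-3-iodo-5-methoxyphenyl)prop-2-enoate; 8 ethyl diazoacetate
Product: 9 ethyl (E)-3-[3-(1-diazo-2-ethoxy-2-oxoethyl)-4-{[3,5-dimethoxy-4-(triisopropylsilyloxy)phenyl]methoxy}-5-methoxyphenyl]prop-2-enoate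
Conditions: Pd(PPh3)4 (5 mol %), Ag2CO3 (0.5 equiv), Et3N (1.3 equiv), toluene, rt, dark
Reagents that add atoms: none
Why: Palladium-catalysed C–H arylation of an acyldiazomethane with an aryl iodide, in which oxidative addition of the C–I bond to zerovalent palladium, silver-assisted removal of iodide, base-assisted palladation of the diazo carbon and reductive elimination form the C3–C3a bond with the diazo group retained, at a temperature at which neither diazo compound should lose N2 or add to the cinnamate.

Step 6
Reactants: 9 ethyl (E)-3-[3-(1-diazo-2-ethoxy-2-oxoethyl)-4-{[3,5-dimethoxy-4-(triisopropylsilyloxy)phenyl]methoxy}-5-methoxyphenyl]prop-2-enoate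
Product: 11 ethyl (2S,3R)-2-[3,5-dimethoxy-4-(triisopropylsilyloxy)phenyl]-5-[(E)-3-ethoxy-3-oxoprop-1-enyl]-7-methoxy-2,3-dihydro-1-benzofuran-3-carboxylate (cis), via dirhodium carbene 10 (not isolated)
Conditions: Rh2(R-PTTL)4 (1 mol %), toluene, −60 °C, slow addition of 9
Reagents that add atoms: none
Why: Rh2(R-PTTL)4 expels N2 from 9 to give the electrophilic donor/acceptor carbene 10, whose carbene carbon (the future C3) lies 1,5 to the OCH2 hydrogens, and one of these is transferred with hydride character through a concerted, asynchronous three-centre transition state while C2–C3 forms, the developing positive charge at C2 being carried by the lone pair of O1 and by ring B. The closest known reaction type is the enantioselective intramolecular 1,5 C–H insertion of 2-(benzyloxy)aryl diazoacetates with chiral dirhodium tetracarboxylates, which gives cis-2-aryl-2,3-dihydrobenzofuran-3-carboxylates. The one ring that closes is the five-membered ring O1–C2–C3–C3a–C7a, by 1,5 insertion, since attack of O1 on the carbene would give a strained four-membered ylide and no other C–H bond is both activated and within geometric reach. C2 is controlled by the catalyst: the phthalimide walls of the ligand pocket should let only one of the two enantiotopic benzylic hydrogens reach the carbene, insertion goes with retention at that carbon, and the R ligand is expected to lead to 2S. C3 is controlled by the same transition state, in which hydrogen and C2 arrive on one face of the carbene with ring B turned away from the ligand wall, placing aryl and ester cis (3R), a kinetic relation that step 7 corrects. The step needs chemoselectivity for insertion over cyclopropanation, carbene dimerisation and addition to ring B, which is secured by the electron-poor cinnamate alkene, the intramolecular 1,5 geometry, slow addition at low temperature and the tempered reactivity of a donor/acceptor carbene.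

Step 7
Reactants: 11 ethyl (2S,3R)-2-[3,5-dimethoxy-4-(triisopropylsilyloxy)phenyl]-5-[(E)-3-ethoxy-3-oxoprop-1-enyl]-7-methoxy-2,3-dihydro-1-benzofuran-3-carboxylate (cis)
Product: 13 ethyl (2S,3S)-2-[3,5-dimethoxy-4-(triisopropylsilyloxy)phenyl]-5-[(E)-3-ethoxy-3-oxoprop-1-enyl]-7-methoxy-2,3-dihydro-1-benzofuran-3-carboxylate (trans), via sodium ester enolate 12 (not isolated)
Conditions: NaOEt (0.3 equiv), EtOH–THF, 0 °C to rt
Reagents that add atoms: none
Why: Base-mediated epimerisation through the planar ester enolate 12, in which C3 is reprotonated reversibly until the thermodynamically preferred trans arrangement of C2 aryl and C3 ester (3S) is reached, C2 stays untouched because expulsion of O1 from the enolate would be the reverse of a 5-endo-trig closure, and ethoxide in ethanol makes any ester exchange degenerate.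

Step 8
Reactants: 13 ethyl (2S,3S)-2-[3,5-dimethoxy-4-(triisopropylsilyloxy)phenyl]-5-[(E)-3-ethoxy-3-oxoprop-1-enyl]-7-methoxy-2,3-dihydro-1-benzofuran-3-carboxylate (trans)
Product: 14 (E)-3-{(2S,3R)-2-[3,5-dimethoxy-4-(triisopropylsilyloxy)phenyl]-3-(hydroxymethyl)-7-methoxy-2,3-dihydro-1-benzofuran-5-yl}prop-2-en-1-ol
Conditions: i-Bu2AlH (6 equiv), CH2Cl2, −78 to −20 °C; aqueous potassium sodium tartrate
Reagents that add atoms: none
Why: Hydride reduction of both esters with i-Bu2AlH takes the enoate in the 1,2 sense to the E allylic alcohol and the C3 ester to the hydroxymethyl group without touching the stereocentres or the silyl ether (the descriptor at C3 changes from S to R only because the priorities change).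

Step 9
Reactants: 14 (E)-3-{(2S,3R)-2-[3,5-dimethoxy-4-(triisopropylsilyloxy)phenyl]-3-(hydroxymethyl)-7-methoxy-2,3-dihydro-1-benzofuran-5-yl}prop-2-en-1-ol
Product: 15 4-{(2S,3R)-3-(hydroxymethyl)-5-[(E)-3-hydroxyprop-1-enyl]-7-methoxy-2,3-dihydro-1-benzofuran-2-yl}-2,6-dimethoxyphenol (target)
Conditions: n-Bu4NF (1.1 equiv), AcOH (1.1 equiv), THF, 0 °C
Reagents that add atoms: none
Why: Fluoride-induced cleavage of the aryl silyl ether, buffered with acetic acid so that the liberated 4-hydroxybenzyl aryl ether is not held as a phenoxide, which could open ring C to a quinone methide.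

## Compound list

1 | syringaldehyde | COc1cc(C=O)cc(OC)c1O | starting material
2 | 3,5-dimethoxy-4-(triisopropylsilyloxy)benzaldehyde | COc1cc(C=O)cc(OC)c1O[Si](C(C)C)(C(C)C)C(C)C | intermediate
3 | [3,5-dimethoxy-4-(triisopropylsilyloxy)phenyl]methanol | COc1cc(CO)cc(OC)c1O[Si](C(C)C)(C(C)C)C(C)C | intermediate
4 | 5-iodovanillin | COc1cc(C=O)cc(I)c1O | starting material
5 | 4-{[3,5-dimethoxy-4-(triisopropylsilyloxy)phenyl]methoxy}-3-iodo-5-methoxybenzaldehyde | COc1cc(C=O)cc(I)c1OCc1cc(OC)c(O[Si](C(C)C)(C(C)C)C(C)C)c(OC)c1 | intermediate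
6 | ethyl (triphenylphosphoranylidene)acetate | CCOC(=O)C=P(c1ccccc1)(c1ccccc1)c1ccccc1 | starting material
7 | ethyl (E)-3-(4-{[3,5-dimethoxy-4-(triisopropylsilyloxy)phenyl]methoxy}-3-iodo-5-methoxyphenyl)prop-2-enoate | CCOC(=O)/C=C/c1cc(I)c(OCc2cc(OC)c(O[Si](C(C)C)(C(C)C)C(C)C)c(OC)c2)c(OC)c1 | intermediate
8 | ethyl diazoacetate | CCOC(=O)C=[N+]=[N-] | starting material
9 | ethyl (E)-3-[3-(1-diazo-2-ethoxy-2-oxoethyl)-4-{[3,5-dimethoxy-4-(triisopropylsilyloxy)phenyl]methoxy}-5-methoxyphenyl]prop-2-enoate | CCOC(=O)/C=C/c1cc(OC)c(OCc2cc(OC)c(O[Si](C(C)C)(C(C)C)C(C)C)c(OC)c2)c(c1)C(=[N+]=[N-])C(=O)OCC | intermediate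
10 | dirhodium carbene from 9 and Rh2(R-PTTL)4, the four bridging carboxylates written as separate ions | CCOC(=O)/C=C/c1cc(OC)c(OCc2cc(OC)c(O[Si](C(C)C)(C(C)C)C(C)C)c(OC)c2)c(c1)C(=[Rh+2][Rh+2])C(=O)OCC.CC(C)(C)[C@H](C(=O)[O-])N1C(=O)c2ccccc2C1=O.CC(C)(C)[C@H](C(=O)[O-])N1C(=O)c2ccccc2C1=O.CC(C)(C)[C@H](C(=O)[O-])N1C(=O)c2ccccc2C1=O.CC(C)(C)[C@H](C(=O)[O-])N1C(=O)c2ccccc2C1=O | intermediate
11 | cis diester, ethyl (2S,3R)-2-[3,5-dimethoxy-4-(triisopropylsilyloxy)phenyl]-5-[(E)-3-ethoxy-3-oxoprop-1-enyl]-7-methoxy-2,3-dihydro-1-benzofuran-3-carboxylate | COc1cc([C@H]2Oc3c(OC)cc(/C=C/C(=O)OCC)cc3[C@H]2C(=O)OCC)cc(OC)c1O[Si](C(C)C)(C(C)C)C(C)C | intermediate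
12 | sodium enolate of the C3 ester, configuration at C2 unchanged | COc1cc([C@H]2Oc3c(OC)cc(/C=C/C(=O)OCC)cc3C2=C([O-])OCC)cc(OC)c1O[Si](C(C)C)(C(C)C)C(C)C.[Na+] | intermediate
13 | trans diester, ethyl (2S,3S)-2-[3,5-dimethoxy-4-(triisopropylsilyloxy)phenyl]-5-[(E)-3-ethoxy-3-oxoprop-1-enyl]-7-methoxy-2,3-dihydro-1-benzofuran-3-carboxylate | COc1cc([C@H]2Oc3c(OC)cc(/C=C/C(=O)OCC)cc3[C@@H]2C(=O)OCC)cc(OC)c1O[Si](C(C)C)(C(C)C)C(C)C | intermediate
14 | (E)-3-{(2S,3R)-2-[3,5-dimethoxy-4-(triisopropylsilyloxy)phenyl]-3-(hydroxymethyl)-7-methoxy-2,3-dihydro-1-benzofuran-5-yl}prop-2-en-1-ol | COc1cc([C@H]2Oc3c(OC)cc(/C=C/CO)cc3[C@@H]2CO)cc(OC)c1O[Si](C(C)C)(C(C)C)C(C)C | intermediate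
15 | 4-{(2S,3R)-3-(hydroxymethyl)-5-[(E)-3-hydroxyprop-1-enyl]-7-methoxy-2,3-dihydro-1-benzofuran-2-yl}-2,6-dimethoxyphenol | COc1cc([C@H]2Oc3c(OC)cc(/C=C/CO)cc3[C@@H]2CO)cc(OC)c1O | target

## Step count and risks

Total step count: 9. Longest linear sequence: 9 steps (1 to 15).

**Step 6.**
- **What may go wrong:** The catalyst may discriminate poorly between the two enantiotopic benzylic hydrogens. The 7-methoxy group twists the benzyloxy group out of the plane of ring A, and the bulky silyloxy-substituted ring B may fit the ligand pocket badly. Carbene dimerisation may also compete.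
- **Fallback:** Stereocontrol is moved into the substrate, setting out from 7.
  - Ethyl (S)-lactate is heated with pyrrolidine to give (2S)-2-hydroxy-1-(pyrrolidin-1-yl)propan-1-one F1.
  - Bromoacetyl bromide and pyridine give its bromoacetate F2.
  - N,N'-ditosylhydrazine and DBU give its diazoacetate F3.
  - F3 is coupled with 7 under the conditions of step 5 to give the auxiliary-bearing aryl diazoacetate F4.
  - Insertion with the matched enantiomer of Rh2(DOSP)4, dirhodium tetrakis[N-(4-dodecylphenylsulfonyl)prolinate], in CH2Cl2 should favour the trans (2S,3S) lactamide ester F5 by double stereodifferentiation.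
  - The products are diastereomers, so the wanted one can be purified on silica gel or by crystallisation whatever the level of induction.
  - Ethanolysis with NaOEt in EtOH exchanges the auxiliary for ethyl and comes back to the route at 13.

**Step 5.**
- **What may go wrong:** The coupling may be slow at the ortho-alkoxy iodide. Dinitrogen may be lost at palladium, followed by carbene migratory insertion. Ethyl diazoacetate may undergo slow dipolar cycloaddition to the cinnamate.
- **Fallback:** The carbon chain and the diazo group are introduced separately, setting out from 7.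
  - Palladium-catalysed arylation of commercial (2-ethoxy-2-oxoethyl)zinc bromide (Reformatsky-type reagent; Pd(dba)2, Q-Phos, THF, rt) gives the arylacetate F6.
  - Regitz diazo transfer (4-acetamidobenzenesulfonyl azide, DBU, MeCN, 0 °C to rt) at its only acidic CH2 comes back to the route at 9.

**Step 7.**
- **What may go wrong:** Equilibration may be incomplete. Ring C may open by β-elimination of the aryloxide from the enolate, which would erase C2. The silyl ether may be lost to ethoxide.
- **Fallback:** C2 is inverted instead of C3, through a cation instead of an enolate, setting out from 9.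
  - Insertion with the enantiomeric catalyst Rh2(S-PTTL)4 gives the (2R,3S) cis diester F7, which already has the correct C3.
  - CF3CO2H in CH2Cl2 at 0 °C ionises the C2–O1 bond reversibly to the benzylic cation, which is stabilised by the 4-silyloxy group of ring B.
  - Reclosure anti to the ester gives the thermodynamic trans isomer and comes back to the route at 13.

## Further compounds

F1 | step 6 | (2S)-2-hydroxy-1-(pyrrolidin-1-yl)propan-1-one | C[C@H](O)C(=O)N1CCCC1
F2 | step 6 | (2S)-1-oxo-1-(pyrrolidin-1-yl)propan-2-yl bromoacetate | C[C@H](OC(=O)CBr)C(=O)N1CCCC1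
F3 | step 6 | (2S)-1-oxo-1-(pyrrolidin-1-yl)propan-2-yl diazoacetate | C[C@H](OC(=O)C=[N+]=[N-])C(=O)N1CCCC1
F4 | step 6 | ethyl (E)-3-[3-(1-diazo-2-oxo-2-{[(2S)-1-oxo-1-(pyrrolidin-1-yl)propan-2-yl]oxy}ethyl)-4-{[3,5-dimethoxy-4-(triisopropylsilyloxy)phenyl]methoxy}-5-methoxyphenyl]prop-2-enoate | CCOC(=O)/C=C/c1cc(OC)c(OCc2cc(OC)c(O[Si](C(C)C)(C(C)C)C(C)C)c(OC)c2)c(c1)C(=[N+]=[N-])C(=O)O[C@@H](C)C(=O)N1CCCC1
F5 | step 6 | (2S)-1-oxo-1-(pyrrolidin-1-yl)propan-2-yl (2S,3S)-2-[3,5-dimethoxy-4-(triisopropylsilyloxy)phenyl]-5-[(E)-3-ethoxy-3-oxoprop-1-enyl]-7-methoxy-2,3-dihydro-1-benzofuran-3-carboxylate | COc1cc([C@H]2Oc3c(OC)cc(/C=C/C(=O)OCC)cc3[C@@H]2C(=O)O[C@@H](C)C(=O)N2CCCC2)cc(OC)c1O[Si](C(C)C)(C(C)C)C(C)C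
F6 | step 5 | ethyl (E)-3-[4-{[3,5-dimethoxy-4-(triisopropylsilyloxy)phenyl]methoxy}-3-(2-ethoxy-2-oxoethyl)-5-methoxyphenyl]prop-2-enoate | CCOC(=O)/C=C/c1cc(OC)c(OCc2cc(OC)c(O[Si](C(C)C)(C(C)C)C(C)C)c(OC)c2)c(CC(=O)OCC)c1
F7 | step 7 | ethyl (2R,3S)-2-[3,5-dimethoxy-4-(triisopropylsilyloxy)phenyl]-5-[(E)-3-ethoxy-3-oxoprop-1-enyl]-7-methoxy-2,3-dihydro-1-benzofuran-3-carboxylate (cis) | COc1cc([C@@H]2Oc3c(OC)cc(/C=C/C(=O)OCC)cc3[C@@H]2C(=O)OCC)cc(OC)c1O[Si](C(C)C)(C(C)C)C(C)C
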